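**Retrosynthetic overview**

1. Numbering: C1 = ring carbinol carbon carrying the crotonyl group, C2 = CHMe, C3 = CHOH, C4 = CH2, C5/C6 = lactone ring-fusion carbons (C6 carries the lactone oxygen), C7 = CH–O-isobutyryl, Cα = lactone CHMe. The crotonyl ketone comes from a C1 aldehyde (Nozaki–Hiyama–Kishi propenylation, oxidation), and the C3 and C7 carbinols from cycloheptane-1,4-dione 17 by reduction directed by the C1 hydroxyl.
2. Dione 17 comes from retro-aldol opening (C3–C6 cleaved) of a tricyclic cyclobutanol, which comes from the intramolecular enone–alkene [2+2] photocycloaddition of cyclopentenone 13. That step forms C3–C4 and C5–C6 and closes the γ-lactone at once (de Mayo two-carbon ring expansion, cyclopentane to cycloheptane).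
3. Enabling feature: C3 and C7 are oxygenated carbons in a 1,5-relationship across C4–C5–C6 (the 1,5-dicarbonyl retron of a de Mayo reaction). The lactone chain O–C(=O)–Cα runs exactly from the oxygen on C6 to C5, so the lactone itself is a three-atom tether that holds the C4=C5 vinyl group over the C6=C3 enol double bond of a cyclopentane-1,3-dione.
4. Enone 13 comes from cyclopentane-1,3-dione 9 (diazo transfer at C6, O–H insertion of 2-methylbut-3-enoic acid, O-silylation at C3). Dione 9 comes from Claisen cyclisation of keto ester 8, made by an anti-selective aldol of silyloxypyruvate 3 with a thiopropionate ketene acetal (sets C1 and C2).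
5. Ring order: cyclopentane (step 7), then γ-lactone and cyclobutane together (step 10), then cycloheptane by fragmentation of the bicyclo[3.2.0] core (step 12).

Key step: step 10

Assumption: 2-methylbut-3-enoic acid is used as the racemate (the two Cα epimers converge in step 11), and the Ph-pybox ligand is used as the enantiomer that delivers the (2R,3R) aldol 6.

**Route**

Step 1
Reactants: 1 methyl 2-(hydroxymethyl)acrylate
Product: 2 methyl 2-{[tert-butyl(diphenyl)silyl]oxymethyl}acrylate
Conditions: TBDPSCl, imidazole, DMF, 0 °C to rt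
Reagents that add atoms: tert-butyl(chloro)diphenylsilane, CC(C)(C)[Si](Cl)(c1ccccc1)c1ccccc1
Why: Standard silylation of a primary alcohol; the bulky, weakly basic silyl ether is chosen because it later sits next to a rhodium carbenoid (no oxonium ylide expected) and must survive HF·pyridine.

Step 2
Reactants: 2 methyl 2-{[tert-butyl(diphenyl)silyl]oxymethyl}acrylate
Product: 3 methyl 3-{[tert-butyl(diphenyl)silyl]oxy}-2-oxopropanoate
Conditions: O3, CH2Cl2, −78 °C; then Me2S
Reagents that add atoms: ozone, [O-][O+]=O
Why: Ozonolysis of the 1,1-disubstituted alkene with reductive work-up should give the α-keto ester and formaldehyde.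

Step 3
Reactants: 4 S-ethyl propanethioate
Product: 5 (Z)-1-(ethylsulfanyl)-1-(trimethylsilyloxy)prop-1-ene
Conditions: LiN(i-Pr)2, THF, −78 °C; then Me3SiCl
Reagents that add atoms: chlorotrimethylsilane, C[Si](C)(C)Cl
Why: Kinetic enolisation of the thioester and O-silylation should give mainly the (Z)-silyl ketene acetal.

Step 4
Reactants: 3 methyl 3-{[tert-butyl(diphenyl)silyl]oxy}-2-oxopropanoate; 5 (Z)-1-(ethylsulfanyl)-1-(trimethylsilyloxy)prop-1-ene
Product: 6 1-methyl 4-S-ethyl (2R,3R)-2-{[tert-butyl(diphenyl)silyl]oxymethyl}-2-hydroxy-3-methyl-4-thiobutanedioate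
Conditions: Sn(OTf)2 (10 mol %), Ph-pybox (12 mol %, enantiomer chosen for the 2R,3R aldol), CH2Cl2, −78 °C; then 1 M HCl, THF
Reagents that add atoms: none
Why: Catalytic enantioselective anti-selective Mukaiyama aldol addition to a chelating α-keto ester: the chiral tin–pybox Lewis acid binds the keto and ester carbonyls, and the open transition state should set the tertiary carbinol (future C1) and the methyl-bearing carbon (future C2) in the anti relationship.

Step 5
Reactants: 6 anti aldol adduct
Product: 7 triethylsilyl ether of 6 at the tertiary hydroxyl, (2R,3R)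
Conditions: Et3SiOTf, 2,6-lutidine, CH2Cl2, −78 to 0 °C
Reagents that add atoms: triethylsilyl trifluoromethanesulfonate, CC[Si](CC)(CC)OS(=O)(=O)C(F)(F)F
Why: Silyl triflate silylation of the hindered tertiary alcohol blocks retro-aldol cleavage in the basic steps that follow.

Step 6
Reactants: 7 silyl-protected thioester
Product: 8 methyl (2R,3R)-2-{[tert-butyl(diphenyl)silyl]oxymethyl}-3-methyl-4-oxo-2-(triethylsilyloxy)pentanoate
Conditions: Me2CuLi, Et2O, −78 °C
Reagents that add atoms: lithium dimethylcuprate, [Li+].C[Cu-]C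
Why: Acyl substitution of a thioester by a lithium dialkylcuprate should give the methyl ketone (its methyl is the future C6) and leave the hindered methyl ester alone.

Step 7
Reactants: 8 keto ester
Product: 9 (4R,5R)-4-{[tert-butyl(diphenyl)silyl]oxymethyl}-5-methyl-4-(triethylsilyloxy)cyclopentane-1,3-dione
Conditions: LiN(SiMe3)2 (2.2 equiv), THF, −78 to 0 °C; then aq NH4Cl
Reagents that add atoms: none
Why: Intramolecular Claisen (Dieckmann-type) condensation: the kinetic methyl-ketone enolate attacks the ester carbonyl in a 5-exo-trig acyl substitution to close the cyclopentane-1,3-dione, with C1 and C2 untouched.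

Step 8
Reactants: 9 cyclopentane-1,3-dione
Product: 10 2-diazo derivative of 9 (diazo group on C6)
Conditions: 4-acetamidobenzenesulfonyl azide, Et3N, MeCN, 0 °C to rt
Reagents that add atoms: 4-acetamidobenzenesulfonyl azide, CC(=O)Nc1ccc(cc1)S(=O)(=O)N=[N+]=[N-]
Why: Regitz diazo transfer to the only doubly activated methylene (C6).

Step 9
Reactants: 10 diazo dione; 11 2-methylbut-3-enoic acid (racemic)
Product: 13 2-(2-methylbut-3-enoyloxy)-3-(triethylsilyloxy)cyclopent-2-enone carrying the C1/C2 substituents of 9 (C7 ketone, acyloxy on C6, silyl enol ether on C3; both Cα epimers), via acyloxy dione enol 12 (not isolated)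
Conditions: Rh2(OAc)4 (1 mol %), CH2Cl2, 40 °C; then Et3SiCl, Et3N, 0 °C
Reagents that add atoms: chlorotriethylsilane, CC[Si](Cl)(CC)CC
Why: Rhodium-carbenoid O–H insertion into the carboxylic acid (faster than cyclopropanation) puts the acyloxy group on C6, and O-silylation of the enol should occur at the oxygen on C3, remote from the quaternary C1, as in enol-ether formation from 4,4-disubstituted cyclic 1,3-diones.

Step 10
Reactants: 13 ester-tethered silyloxy enone
Product: 14 tricyclic photoadduct: cyclobutane C3–C4–C5–C6 cis-fused to the cyclopentanone (bond C3–C6) and to the new γ-lactone (bond C5–C6), C4/C5 on the ring face opposite the C2 methyl, both Cα epimers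
Conditions: hν (350 nm), degassed benzene (0.003 M), 50 °C
Reagents that add atoms: none
Why: Excitation of the enone chromophore gives the triplet, which adds to the tethered vinyl group in an intramolecular [2+2] photocycloaddition (first half of a de Mayo sequence); the closest known reactions are the intramolecular de Mayo reactions of 2-alkenyl cyclopentane-1,3-dione enol derivatives and the photocycloadditions of 2-alkenyloxy- and 2-acylamino-enones. The three-atom O–C(=O)–Cα tether makes the first bond C6–C5 by 5-exo-trig closure (rule of five), which closes the γ-lactone, and the 1,4-biradical then collapses by C4–C3 bond formation to the cyclobutane, a fused rather than crossed adduct because the crossed mode would need a six-membered first ring. C6 and C3 become quaternary centres fixed relative to each other by the cis fusion of the four-membered ring, and C5 is set by the enone face the vinyl group adds to, which should be the face opposite the C2 methyl group on the carbon next to C3 and opposite the C1 silyloxy group. The step needs regioselectivity (C4 to C3, not to C7), secured by locking the enol as its C3 silyl ether, and facial selectivity, secured by C2 and C1; Cα is not controlled here and is corrected in step 11. The ester must reach its s-cis rotamer for closure, so the irradiation is run dilute and warm, and the product stores the C3–C6 bond that is broken in step 12.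

Step 11
Reactants: 14 tricyclic photoadduct (Cα epimers)
Product: 15 tricyclic photoadduct as the single Cα epimer (lactone methyl cis to C4)
Conditions: LiN(i-Pr)2, THF, −78 °C; then 2,6-di-tert-butyl-4-methylphenol, −78 °C
Reagents that add atoms: none
Why: The lactone α-CH is the only acidic C–H (C7 is flanked by two quaternary carbons), and kinetic protonation of the enolate from the convex face, cis to H5 and away from the cyclobutane CH2 (C4), should converge both epimers to the Cα configuration of the target.

Step 12
Reactants: 15 tricyclic photoadduct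
Product: 17 cycloheptane-1,4-dione (C3 and C7 ketones) with cis-fused γ-lactone at C5/C6, free C1 hydroxyl and C1 CH2OTBDPS, via cyclobutanol 16 (not isolated)
Conditions: HF·pyridine, pyridine, THF, 0 °C to rt
Reagents that add atoms: none
Why: Fluoride removes both triethylsilyl ethers, and the freed β-hydroxy ketone in the strained cyclobutane undergoes retro-aldol cleavage of the C3–C6 bond (second half of the de Mayo reaction) to the seven-membered ring; the C6 enol should be protonated on the face of H5, away from the C5–C4 bond, which gives the cis-fused lactone.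

Step 13
Reactants: 17 cycloheptane-1,4-dione
Product: 18 triol (C1 tertiary, C3 and C7 secondary hydroxyls, both trans to the C1 hydroxyl)
Conditions: Me4NBH(OAc)3 (excess), MeCN/AcOH, −20 °C to rt
Reagents that add atoms: none
Why: Hydroxyl-directed (Evans–Saksena-type) reduction: the borohydride bound to the C1 oxygen should deliver hydride intramolecularly to the β-keto group C3 and the α-keto group C7 from the face of the C1 oxygen, so both new hydroxyls end up trans to it as in the target.

Step 14
Reactants: 18 triol
Product: 19 C3 triisopropylsilyl ether of 18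
Conditions: i-Pr3SiOTf (1.05 equiv), 2,6-lutidine, CH2Cl2, −78 °C
Reagents that add atoms: triisopropylsilyl trifluoromethanesulfonate, CC(C)[Si](OS(=O)(=O)C(F)(F)F)(C(C)C)C(C)C
Why: The bulky silyl triflate should select the less hindered secondary hydroxyl at C3 over the C7 hydroxyl (flanked by quaternary C1 and ring-fusion C6) and the tertiary C1 hydroxyl.

Step 15
Reactants: 19 C3 silyl ether
Product: 20 C7 isobutyrate of 19
Conditions: (i-PrCO)2O, DMAP, Et3N, CH2Cl2, rt to 35 °C
Reagents that add atoms: isobutyric anhydride, CC(C)C(=O)OC(=O)C(C)C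
Why: DMAP-catalysed acylation of the only free secondary alcohol; the tertiary C1 hydroxyl should not react.

Step 16
Reactants: 20 C7 isobutyrate
Product: 21 primary alcohol (C1 CH2OH; C3 silyl ether kept)
Conditions: Bu4NF/AcOH (1:1), THF, 0 °C to rt
Reagents that add atoms: none
Why: Buffered fluoride should cleave the primary tert-butyldiphenylsilyl ether faster than the secondary triisopropylsilyl ether, and the buffer suppresses isobutyryl migration to the new primary hydroxyl.

Step 17
Reactants: 21 primary alcohol
Product: 22 α-hydroxy aldehyde (C1 CHO)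
Conditions: DMP, NaHCO3, CH2Cl2, 0 °C to rt
Reagents that add atoms: none
Why: Mild periodinane oxidation of the primary alcohol; the tertiary hydroxyl is inert and C3 is protected, so no lactol can form.

Step 18
Reactants: 22 α-hydroxy aldehyde
Product: 23 allylic alcohols (C1 bears (E)-1-hydroxybut-2-enyl; both carbinol epimers)
Conditions: (E)-1-bromoprop-1-ene, CrCl2, NiCl2 (cat.), DMF, rt
Reagents that add atoms: (E)-1-bromoprop-1-ene, C/C=C/Br
Why: Nozaki–Hiyama–Kishi alkenylation should add the propenyl group to the aldehyde only, with retention of the E geometry and without touching lactone or isobutyrate; the new carbinol configuration is irrelevant because it is oxidised next.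

Step 19
Reactants: 23 allylic alcohols
Product: 24 C3 triisopropylsilyl ether of the target
Conditions: DMP, NaHCO3, CH2Cl2, rt
Reagents that add atoms: none
Why: Oxidation of the secondary allylic alcohol to the E-enone; the tertiary α-hydroxyl cannot be oxidised.

Step 20
Reactants: 24 silyl-protected target
Product: 25 CNP0268641.1
Conditions: HF·pyridine, THF, rt
Reagents that add atoms: none
Why: Fluoride cleavage of the last silyl ether under mildly acidic conditions that should neither isomerise the enone nor move the isobutyrate.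

**Compound list**

1 | methyl 2-(hydroxymethyl)acrylate | C=C(CO)C(=O)OC | starting material
2 | methyl 2-{[tert-butyl(diphenyl)silyl]oxymethyl}acrylate | CC(C)(C)[Si](c1ccccc1)(c1ccccc1)OCC(=C)C(=O)OC | intermediate
3 | methyl 3-{[tert-butyl(diphenyl)silyl]oxy}-2-oxopropanoate | CC(C)(C)[Si](c1ccccc1)(c1ccccc1)OCC(=O)C(=O)OC | intermediate
4 | S-ethyl propanethioate | CCC(=O)SCC | starting material
5 | (Z)-1-(ethylsulfanyl)-1-(trimethylsilyloxy)prop-1-ene | C/C=C(/O[Si](C)(C)C)SCC | intermediate
6 | 1-methyl 4-S-ethyl (2R,3R)-2-{[tert-butyl(diphenyl)silyl]oxymethyl}-2-hydroxy-3-methyl-4-thiobutanedioate | CC(C)(C)[Si](c1ccccc1)(c1ccccc1)OC[C@@](O)(C(=O)OC)[C@@H](C)C(=O)SCC | intermediate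
7 | triethylsilyl ether of 6 at the tertiary hydroxyl | CC(C)(C)[Si](c1ccccc1)(c1ccccc1)OC[C@@](O[Si](CC)(CC)CC)(C(=O)OC)[C@@H](C)C(=O)SCC | intermediate
8 | methyl (2R,3R)-2-{[tert-butyl(diphenyl)silyl]oxymethyl}-3-methyl-4-oxo-2-(triethylsilyloxy)pentanoate | CC(C)(C)[Si](c1ccccc1)(c1ccccc1)OC[C@@](O[Si](CC)(CC)CC)(C(=O)OC)[C@@H](C)C(C)=O | intermediate
9 | (4R,5R)-4-{[tert-butyl(diphenyl)silyl]oxymethyl}-5-methyl-4-(triethylsilyloxy)cyclopentane-1,3-dione (C2 methyl cis to the C1 silyloxy group) | CC(C)(C)[Si](c1ccccc1)(c1ccccc1)OC[C@]1(O[Si](CC)(CC)CC)[C@@H](C)C(=O)CC1=O | intermediate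
10 | 2-diazo derivative of 9 (diazo on C6) | CC(C)(C)[Si](c1ccccc1)(c1ccccc1)OC[C@]1(O[Si](CC)(CC)CC)[C@@H](C)C(=O)C(=[N+]=[N-])C1=O | intermediate
11 | 2-methylbut-3-enoic acid (racemic) | C=CC(C)C(O)=O | starting material
12 | 3-hydroxy-2-(2-methylbut-3-enoyloxy)cyclopent-2-enone with the C1/C2 substituents of 9 (enol of the 2-acyloxy dione; Cα epimers) | CC(C)(C)[Si](c1ccccc1)(c1ccccc1)OC[C@]1(O[Si](CC)(CC)CC)[C@@H](C)C(O)=C(OC(=O)C(C)C=C)C1=O | intermediate
13 | C3 O-triethylsilyl enol ether of 12 (C7 ketone, C6 acyloxy, C3 silyloxy; Cα epimers) | CC(C)(C)[Si](c1ccccc1)(c1ccccc1)OC[C@]1(O[Si](CC)(CC)CC)[C@@H](C)C(O[Si](CC)(CC)CC)=C(OC(=O)C(C)C=C)C1=O | intermediate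
14 | tricyclic photoadduct: cyclobutane C3–C4–C5–C6 cis-fused to the cyclopentanone and to the γ-lactone, C4/C5 anti to the C2 methyl (Cα epimers) | CC(C)(C)[Si](c1ccccc1)(c1ccccc1)OC[C@]1(O[Si](CC)(CC)CC)[C@@H](C)[C@]3(O[Si](CC)(CC)CC)C[C@@H]2[C@]3(OC(=O)C2C)C1=O | intermediate
15 | photoadduct 14 as the single Cα epimer (lactone methyl cis to C4) | CC(C)(C)[Si](c1ccccc1)(c1ccccc1)OC[C@]1(O[Si](CC)(CC)CC)[C@@H](C)[C@]3(O[Si](CC)(CC)CC)C[C@@H]2[C@]3(OC(=O)[C@@H]2C)C1=O | intermediate
16 | cyclobutanol from 15 (C1 and C3 hydroxyls free) | CC(C)(C)[Si](c1ccccc1)(c1ccccc1)OC[C@]1(O)[C@@H](C)[C@]3(O)C[C@@H]2[C@]3(OC(=O)[C@@H]2C)C1=O | intermediate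
17 | cycloheptane-1,4-dione (C3, C7 ketones) with cis-fused γ-lactone at C5/C6, C1 hydroxyl (cis to C2 methyl) and C1 CH2OTBDPS | CC(C)(C)[Si](c1ccccc1)(c1ccccc1)OC[C@]1(O)[C@@H](C)C(=O)C[C@@H]2[C@@H](OC(=O)[C@@H]2C)C1=O | intermediate
18 | triol from 17 (C3 and C7 hydroxyls trans to the C1 hydroxyl) | CC(C)(C)[Si](c1ccccc1)(c1ccccc1)OC[C@]1(O)[C@@H](C)[C@H](O)C[C@@H]2[C@@H](OC(=O)[C@@H]2C)[C@@H]1O | intermediate
19 | C3 triisopropylsilyl ether of 18 | CC(C)(C)[Si](c1ccccc1)(c1ccccc1)OC[C@]1(O)[C@@H](C)[C@H](O[Si](C(C)C)(C(C)C)C(C)C)C[C@@H]2[C@@H](OC(=O)[C@@H]2C)[C@@H]1O | intermediate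
20 | C7 isobutyrate of 19 | CC(C)(C)[Si](c1ccccc1)(c1ccccc1)OC[C@]1(O)[C@@H](C)[C@H](O[Si](C(C)C)(C(C)C)C(C)C)C[C@@H]2[C@@H](OC(=O)[C@@H]2C)[C@@H]1OC(=O)C(C)C | intermediate
21 | primary alcohol from 20 (C1 CH2OH) | OC[C@]1(O)[C@@H](C)[C@H](O[Si](C(C)C)(C(C)C)C(C)C)C[C@@H]2[C@@H](OC(=O)[C@@H]2C)[C@@H]1OC(=O)C(C)C | intermediate
22 | α-hydroxy aldehyde (C1 CHO) | O=C[C@]1(O)[C@@H](C)[C@H](O[Si](C(C)C)(C(C)C)C(C)C)C[C@@H]2[C@@H](OC(=O)[C@@H]2C)[C@@H]1OC(=O)C(C)C | intermediate
23 | allylic alcohols, C1 bearing (E)-1-hydroxybut-2-enyl (carbinol epimers) | C/C=C/C(O)[C@]1(O)[C@@H](C)[C@H](O[Si](C(C)C)(C(C)C)C(C)C)C[C@@H]2[C@@H](OC(=O)[C@@H]2C)[C@@H]1OC(=O)C(C)C | intermediate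
24 | C3 triisopropylsilyl ether of the target | C/C=C/C(=O)[C@]1(O)[C@@H](C)[C@H](O[Si](C(C)C)(C(C)C)C(C)C)C[C@@H]2[C@@H](OC(=O)[C@@H]2C)[C@@H]1OC(=O)C(C)C | intermediate
25 | CNP0268641.1 | C/C=C/C(=O)[C@]1(O)[C@@H](C)[C@H](O)C[C@@H]2[C@@H](OC(=O)[C@@H]2C)[C@@H]1OC(=O)C(C)C | target

**Step count and risks**

Total step count: 20. Longest linear sequence: 19 steps (steps 1, 2 and 4 to 20; step 3 is a one-step branch).

Steps most likely to fail:

Step 10 (key step). The excited enone may decay without bonding because the enol ester tether stays in its extended rotamer, so that acyl shift or intermolecular dimerisation wins, or the vinyl group may add with poor facial selectivity. The fallback replaces the ester tether by a conformationally free ether tether and makes the lactone carbonyl afterwards. It sets out from diazo dione 10: Rh2(OAc)4-catalysed O–H insertion into racemic 2-methylbut-3-en-1-ol gives the 2-alkenyloxy dione enol F1, which is silylated (Et3SiCl, Et3N) to the ether-tethered silyl enol ether F2. Irradiation, a known cycloaddition mode of 2-alkenyloxy enones, gives the tetrahydrofuran-fused photoadduct F3. Its only ring O–CH2 group (C6 is quaternary) is then oxidised to the lactone carbonyl with RuCl3 (cat.)/NaIO4 in a short reaction, which brings the route back to 14.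

Step 13. Ligand exchange at the hindered tertiary C1 hydroxyl may be slow, or delivery to the α-keto group C7 through the five-membered transition state may be poor, leaving C7 unreduced or eroding the selectivity.

Step 11. The proton may be delivered to both faces of the lactone enolate, so that the Cα epimers do not converge. The fallback sets Cα by hydrogenation instead of protonation. It sets out from 14: LiN(i-Pr)2 and PhSeBr give the α-phenylselanyl lactone F4, and H2O2 oxidation with selenoxide syn-elimination toward the methyl group gives the α-methylene lactone F5. Hydrogenation with RhCl(PPh3)3 and H2 adds hydrogen from the convex face of the lactone, which places the methyl group cis to C4 and brings the route back to 15.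

Further compounds
F1 | step 10 | 3-hydroxy-2-(2-methylbut-3-enyloxy)cyclopent-2-enone with the C1/C2 substituents of 9 (enol of the 2-alkoxy dione) | CC(C)(C)[Si](c1ccccc1)(c1ccccc1)OC[C@]1(O[Si](CC)(CC)CC)[C@@H](C)C(O)=C(OCC(C)C=C)C1=O
F2 | step 10 | C3 O-triethylsilyl enol ether of F1 | CC(C)(C)[Si](c1ccccc1)(c1ccccc1)OC[C@]1(O[Si](CC)(CC)CC)[C@@H](C)C(O[Si](CC)(CC)CC)=C(OCC(C)C=C)C1=O
F3 | step 10 | tetrahydrofuran-fused photoadduct (ether analogue of 14) | CC(C)(C)[Si](c1ccccc1)(c1ccccc1)OC[C@]1(O[Si](CC)(CC)CC)[C@@H](C)[C@]3(O[Si](CC)(CC)CC)C[C@@H]2[C@]3(OCC2C)C1=O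
F4 | step 11 | α-phenylselanyl lactone from 14 | CC(C)(C)[Si](c1ccccc1)(c1ccccc1)OC[C@]1(O[Si](CC)(CC)CC)[C@@H](C)[C@]3(O[Si](CC)(CC)CC)C[C@@H]2[C@]3(OC(=O)C2(C)[Se]c4ccccc4)C1=O
F5 | step 11 | α-methylene lactone from F4 | CC(C)(C)[Si](c1ccccc1)(c1ccccc1)OC[C@]1(O[Si](CC)(CC)CC)[C@@H](C)[C@]3(O[Si](CC)(CC)CC)C[C@@H]2[C@]3(OC(=O)C2=C)C1=O
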